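The route rests on cutting the C5–O5 bond and tracing O5 back to the target's own carboxyl group. In the cyclohexene ring (C1 bears the ester carbon C7, C2 is the alkene CH, C3–C5 bear O3–O5, C6 is CH2), C7 and O5 are 1,3-related across C6, so the C7 carboxylate can reach C5 over one ring face. Iodolactonization of the precursor, commercial (R)-cyclohex-3-ene-1-carboxylic acid with its single stereocentre at C1, closes a temporary C7–O5 γ-lactone, puts iodine on C4 and sets both new centres in one operation. The iodide then gives the C3=C4 alkene, methanolysis returns C7 as the methyl ester, and O5 directs the cis-diol to the opposite face.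

Key step: step 1

Atom labels follow the target numbering above. In lactones 2–4 the systematic locants C1–C5 and C7 coincide with it (target C6 is C8 and O5 is O6 there); in acid 1 the alkene named C3=C4 is C5=C4 of the target.

Assumption on the chemistry: the bromination in step 3 is taken to place bromine on C2, on the face away from the lactone bridge; the C2 epimer or an allylically transposed C4 bromide would converge on the same dienol 6 in step 4.

Step 1
Reactants: 1 (R)-cyclohex-3-ene-1-carboxylic acid
Product: 2 (1R,4R,5R)-4-iodo-6-oxabicyclo[3.2.1]octan-7-one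
Conditions: I2 (1.5 equiv), NaHCO3 (3 equiv), CH2Cl2/H2O, 0 °C to rt, dark; Na2S2O3 wash
Reagents that add atoms: iodine, [I][I]
Why: Iodine adds reversibly to the C4=C5 alkene to give iodonium ions on both faces, and the C7 carboxylate, anchored on C1, opens the one on the far face by backside attack at C5 (iodolactonization, the halocyclization of a γ,δ-unsaturated acid under bicarbonate-buffered kinetic conditions). The single ring formed, the γ-lactone O5–C7–C1–C6–C5, closes in the 5-exo mode; the alternative 6-endo attack at C4 would give the bicyclo[2.2.2] δ-lactone and is disfavoured because the tether reaches the nearer carbon through the less strained transition state. The configuration at C5 is dictated by C1, since the carboxylate can bridge only the ring face on which it stands (from the conformer with an axial carboxyl group), and C4 follows from the anti, trans-diaxial addition that leaves iodine on the opposite face. The step therefore needs C5-over-C4 regioselectivity and face selectivity, and the short tether secures both: the iodonium ion syn to the carboxylate cannot be captured and reverts to the alkene.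

Step 2
Reactants: 2 (1R,4R,5R)-4-iodo-6-oxabicyclo[3.2.1]octan-7-one
Product: 3 (1R,5R)-6-oxabicyclo[3.2.1]oct-3-en-7-one
Conditions: DBU (1.5 equiv), toluene, 90 °C
Reagents that add atoms: none
Why: E2 dehydroiodination: the axial C4 iodide is anti-periplanar only to the axial C3–H (loss of the C5–H would need a bridgehead alkene), so DBU should give the C3=C4 alkene alone, with C1 and C5 untouched.

Step 3
Reactants: 3 (1R,5R)-6-oxabicyclo[3.2.1]oct-3-en-7-one
Product: 4 (1R,2S,5R)-2-bromo-6-oxabicyclo[3.2.1]oct-3-en-7-one
Conditions: NBS (1.1 equiv), AIBN (5 mol%), PhCF3, 80 °C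
Reagents that add atoms: N-bromosuccinimide, O=C1CCC(=O)N1Br
Why: Wohl–Ziegler allylic bromination: the axial C2–H overlaps with the alkene π system and is abstracted (the bridgehead C5–H lies in the alkene plane and is not activated), and the allyl radical should take bromine at C2 from the face away from the lactone bridge, which sets a C2 centre that is destroyed again in step 4.

Step 4
Reactants: 4 (1R,2S,5R)-2-bromo-6-oxabicyclo[3.2.1]oct-3-en-7-one
Product: 6 methyl (5R)-5-hydroxycyclohexa-1,3-diene-1-carboxylate, via bromo hydroxy ester 5 (not isolated)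
Conditions: K2CO3 (2 equiv), MeOH, 0 °C, short reaction time
Reagents that add atoms: methanol, CO
Why: Base-mediated transesterification opens the strained γ-lactone to methyl ester 5 and frees O5, and the C1–H, now α to the ester, is then lost together with the C2 bromide in an E1cB-type β-elimination to the conjugated dienoate; the C5–O bond is never broken, so C5 stays R while the centres at C1 and C2 disappear.

Step 5
Reactants: 6 methyl (5R)-5-hydroxycyclohexa-1,3-diene-1-carboxylate; 7 (2E)-3-methylpent-2-enoic acid
Product: 9 methyl (5R)-5-{[(2E)-3-methylpent-2-enoyl]oxy}cyclohexa-1,3-diene-1-carboxylate, via O-acylisourea 8 (not isolated)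
Conditions: 7 (1.2 equiv), DIC (1.2 equiv), DMAP (10 mol%), CH2Cl2, 0 °C
Reagents that add atoms: (2E)-3-methylpent-2-enoic acid (7), CC/C(C)=C/C(=O)O
Why: Steglich esterification: DIC converts 7 into O-acylisourea 8 and DMAP relays the acyl group to O5, the only hydroxyl present, with retention at C5 (the C5–O bond is not broken); the absence of an acid chloride and of stoichiometric trialkylamine avoids a vinylketene pathway that could scramble the E alkene.

Step 6
Reactants: 9 methyl (5R)-5-{[(2E)-3-methylpent-2-enoyl]oxy}cyclohexa-1,3-diene-1-carboxylate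
Product: 10 methyl (3R,4R,5R)-3,4-dihydroxy-5-{[(2E)-3-methylpent-2-enoyl]oxy}cyclohex-1-ene-1-carboxylate (methyl 5-O-acylshikimate; shikimate configuration, the C4 descriptor reads R only because C5 outranks C3 here)
Conditions: OsO4 (2 mol%), NMO (1.1 equiv), acetone/H2O (8:1), 0 °C; Na2SO3 work-up
Reagents that add atoms: osmium tetroxide (catalytic oxygen carrier), O=[Os](=O)(=O)=O; N-methylmorpholine N-oxide, C[N+]1([O-])CCOCC1; water, O
Why: Catalytic OsO4/NMO cis-dihydroxylation ([3+2] cycloaddition, then hydrolysis of the osmate ester): C3=C4 is the most electron-rich alkene (C1=C2 and the side-chain alkene are each directly conjugated with an ester carbonyl), and OsO4 should add suprafacially to the face opposite the allylic C5 acyloxy group, which sets C3 and C4 cis to each other and trans to O5.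

Step 7
Reactants: 7 (2E)-3-methylpent-2-enoic acid
Product: 12 (2E)-3-methylpent-2-enamide, via acyl imidazolide 11 (not isolated)
Conditions: CDI (1.1 equiv), THF, rt; then NH3 (28% aq.), 0 °C
Reagents that add atoms: ammonia, N
Why: Amide formation through an acyl imidazolide: CDI activates 7 without strong base and ammonia displaces imidazole; the β,β-disubstituted alkene resists conjugate addition and keeps its E geometry.

Step 8
Reactants: 12 (2E)-3-methylpent-2-enamide
Product: 14 (2E)-1,1,1-trimethoxy-3-methylpent-2-ene, via imidate salt 13 (not isolated)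
Conditions: Me3OBF4 (1.05 equiv), CH2Cl2, rt; then MeOH (6 equiv), Et2O, rt; filter, distil from K2CO3
Reagents that add atoms: trimethyloxonium tetrafluoroborate, C[O+](C)C.F[B-](F)(F)F; methanol, CO
Why: O-Methylation of the primary amide by the oxonium salt gives imidate salt 13, whose alcoholysis by methanol with loss of NH4BF4 is the second stage of the Pinner orthoester synthesis; the non-nucleophilic BF4 counter-ion cannot dealkylate the salt back to the amide, and the alkene is a spectator.

Step 9
Reactants: 10 methyl (3R,4R,5R)-3,4-dihydroxy-5-{[(2E)-3-methylpent-2-enoyl]oxy}cyclohex-1-ene-1-carboxylate; 14 (2E)-1,1,1-trimethoxy-3-methylpent-2-ene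
Product: 16 methyl (3R,4S,5R)-4-hydroxy-3,5-bis{[(2E)-3-methylpent-2-enoyl]oxy}cyclohex-1-ene-1-carboxylate (the target), via cyclic orthoester 15 (not isolated)
Conditions: 14 (2 equiv), CSA (5 mol%), 4 Å MS, CH2Cl2, rt; then AcOH/H2O (4:1), 0 °C; neutral work-up
Reagents that add atoms: (2E)-1,1,1-trimethoxy-3-methylpent-2-ene (14), CC/C(C)=C/C(OC)(OC)OC; water, O
Why: Acid-catalysed orthoester exchange followed by mild hydrolysis: only the cis-3,4-diol can span the orthoester carbon to give dioxolane 15 (both epimers at the new orthoester carbon, which is lost again), and the hemiorthoester formed on hydrolysis should open, as is usual for cyclic orthoesters on six-membered rings, to the axial ester and the equatorial alcohol, that is acyl on the pseudoaxial O3 and free O4, with no ring stereocentre touched.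

Compound list
1 | (R)-cyclohex-3-ene-1-carboxylic acid | OC(=O)[C@H]1CC=CCC1 | starting material
2 | (1R,4R,5R)-4-iodo-6-oxabicyclo[3.2.1]octan-7-one | O=C1O[C@@H]2C[C@H]1CC[C@H]2I | intermediate
3 | (1R,5R)-6-oxabicyclo[3.2.1]oct-3-en-7-one | O=C1O[C@@H]2C[C@H]1CC=C2 | intermediate
4 | (1R,2S,5R)-2-bromo-6-oxabicyclo[3.2.1]oct-3-en-7-one | O=C1O[C@@H]2C[C@H]1[C@@H](Br)C=C2 | intermediate
5 | methyl (1R,2S,5R)-2-bromo-5-hydroxycyclohex-3-ene-1-carboxylate (bromo hydroxy ester, formed in the flask) | COC(=O)[C@H]1C[C@@H](O)C=C[C@@H]1Br | intermediate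
6 | methyl (5R)-5-hydroxycyclohexa-1,3-diene-1-carboxylate | COC(=O)C1=CC=C[C@H](O)C1 | intermediate
7 | (2E)-3-methylpent-2-enoic acid | CC/C(C)=C/C(=O)O | starting material
8 | O-[(2E)-3-methylpent-2-enoyl]-N,N'-diisopropylisourea (O-acylisourea, formed in the flask) | CC/C(C)=C/C(=O)OC(=NC(C)C)NC(C)C | intermediate
9 | methyl (5R)-5-{[(2E)-3-methylpent-2-enoyl]oxy}cyclohexa-1,3-diene-1-carboxylate | COC(=O)C1=CC=C[C@H](OC(=O)/C=C(\C)CC)C1 | intermediate
10 | methyl (3R,4R,5R)-3,4-dihydroxy-5-{[(2E)-3-methylpent-2-enoyl]oxy}cyclohex-1-ene-1-carboxylate (methyl 5-O-acylshikimate) | O[C@@H]1C=C(C(=O)OC)C[C@@H](OC(=O)/C=C(\C)CC)[C@@H]1O | intermediate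
11 | 1-[(2E)-3-methylpent-2-enoyl]-1H-imidazole (acyl imidazolide, formed in the flask) | CC/C(C)=C/C(=O)n1ccnc1 | intermediate
12 | (2E)-3-methylpent-2-enamide | CC/C(C)=C/C(N)=O | intermediate
13 | methyl (2E)-3-methylpent-2-enimidate hydrotetrafluoroborate (imidate salt, formed in the flask) | CC/C(C)=C/C(=[NH2+])OC.F[B-](F)(F)F | intermediate
14 | (2E)-1,1,1-trimethoxy-3-methylpent-2-ene | CC/C(C)=C/C(OC)(OC)OC | intermediate
15 | methyl 3,4-O-[(2E)-1-methoxy-3-methylpent-2-en-1-ylidene]-5-O-[(2E)-3-methylpent-2-enoyl]shikimate (cyclic orthoester, both epimers at the orthoester carbon, formed in the flask) | COC1(/C=C(\C)CC)O[C@@H]2C=C(C(=O)OC)C[C@@H](OC(=O)/C=C(\C)CC)[C@@H]2O1 | intermediate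
16 | methyl (3R,4S,5R)-4-hydroxy-3,5-bis{[(2E)-3-methylpent-2-enoyl]oxy}cyclohex-1-ene-1-carboxylate | CC/C(C)=C/C(=O)O[C@@H]1C=C(C(=O)OC)C[C@@H](OC(=O)/C=C(\C)CC)[C@@H]1O | target

Total step count: 9.
Longest linear sequence: 7 steps (steps 1, 2, 3, 4, 5, 6 and 9); steps 7 and 8 are a two-step side branch to orthoester 14.

Steps most likely to fail

Step 8. The conjugated imidate salt may be alcoholysed only slowly, methanol may add to the activated alkene, or the orthoester may lose methanol or alkene geometry on distillation. The fallback needs no orthoester: it sets out from diol 10 and returns to the route at 16. CDI in CH2Cl2 should close the cis-diol to the cyclic carbonate methyl 3,4-O-carbonyl-5-O-[(2E)-3-methylpent-2-enoyl]shikimate F1. The zerovalent palladium catalyst Pd(PPh3)4 (5 mol%) with acid 7 in THF at rt should then ionise only the allylic C3–O bond, since O4 is not allylic, with loss of CO2 (Tsuji–Trost opening of a vinyl cyclic carbonate). The carboxylate should attack the allyl terminus remote from the ester, C3, anti to palladium, so that double inversion gives the 3-O-acyl, 4-hydroxy compound 16 with retention.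

Step 9. The alkene may isomerise in the dialkoxycarbenium ion during exchange, the hemiorthoester may open partly toward O4, or the acyl group may migrate from O3 to O4 after hydrolysis. The fallback replaces stereoelectronic control by temporary protection of O4: it sets out from 10 and returns at 16. Diarylborinic-acid catalysis (2-aminoethyl diphenylborinate 10 mol%, Ag2O, 2-(bromomethyl)naphthalene, MeCN, 40 °C) should alkylate the equatorial oxygen of the cis-diol and give methyl 4-O-(naphthalen-2-ylmethyl)-5-O-[(2E)-3-methylpent-2-enoyl]shikimate F2. Carbodiimide esterification of the one remaining hydroxyl with 7 via 8 gives methyl 3,5-di-O-[(2E)-3-methylpent-2-enoyl]-4-O-(naphthalen-2-ylmethyl)shikimate F3, and DDQ in wet CH2Cl2 removes the naphthylmethyl ether.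

Step 6. OsO4 may also attack the side-chain alkene, facial selectivity may be incomplete, or the O5 acyl group may migrate in the diol. The fallback dihydroxylates before any side chain is present: it sets out from dienol 6 and returns at 10. OsO4/NMO on the free alcohol, approaching anti to the allylic hydroxyl, should give methyl shikimate F4. 2,2-Dimethoxypropane with catalytic TsOH gives methyl 3,4-O-isopropylideneshikimate F5. Esterification of O5 with 7 via 8 gives methyl 3,4-O-isopropylidene-5-O-[(2E)-3-methylpent-2-enoyl]shikimate F6, and AcOH/H2O (4:1) at 40 °C removes the acetonide.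

Further compounds
F1 | step 8 | methyl 3,4-O-carbonyl-5-O-[(2E)-3-methylpent-2-enoyl]shikimate | O=C1O[C@@H]2C=C(C(=O)OC)C[C@@H](OC(=O)/C=C(\C)CC)[C@@H]2O1
F2 | step 9 | methyl 4-O-(naphthalen-2-ylmethyl)-5-O-[(2E)-3-methylpent-2-enoyl]shikimate | O[C@@H]1C=C(C(=O)OC)C[C@@H](OC(=O)/C=C(\C)CC)[C@@H]1OCc1ccc2ccccc2c1
F3 | step 9 | methyl 3,5-di-O-[(2E)-3-methylpent-2-enoyl]-4-O-(naphthalen-2-ylmethyl)shikimate | CC/C(C)=C/C(=O)O[C@@H]1C=C(C(=O)OC)C[C@@H](OC(=O)/C=C(\C)CC)[C@@H]1OCc1ccc2ccccc2c1
F4 | step 6 | methyl shikimate, methyl (3R,4S,5R)-3,4,5-trihydroxycyclohex-1-ene-1-carboxylate | O[C@@H]1C=C(C(=O)OC)C[C@@H](O)[C@@H]1O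
F5 | step 6 | methyl 3,4-O-isopropylideneshikimate | CC1(C)O[C@@H]2C=C(C(=O)OC)C[C@@H](O)[C@@H]2O1
F6 | step 6 | methyl 3,4-O-isopropylidene-5-O-[(2E)-3-methylpent-2-enoyl]shikimate | CC1(C)O[C@@H]2C=C(C(=O)OC)C[C@@H](OC(=O)/C=C(\C)CC)[C@@H]2O1
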